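In a world of one first-order step the substrate loses the same share of itself in every equal stretch of time, so one half-life carries you from a reading to any later time. The earlier runs let you test that.

| flask | substrate | reagent | scavenger | remark | time |
|---|---|---|---|---|---|
| Friday's | 0.10 M | 1.2 equiv | 0.85 equiv | run made earlier |  |
| Sunday's | 0.10 M | 1.2 equiv | 1.3 equiv | run made earlier |  |
| gamma | 0.10 M | 1.20 equiv | 1.20 equiv |  | 3.0 min |
| delta | 0.10 M | 1.20 equiv | 1.80 equiv |  | 3.0 min |

- Friday's (time / s: substrate / %, product / %): 30.0: 17, 23; 60.0: 7, 45; 90.0: 6, 63; 120: 0, 74
- Sunday's (time / s: substrate / %, product / %): 30.0: 18, 21; 60.0: 8, 48; 90.0: 5, 63; 120: 1, 72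

(standard deviation of a reading: 1.5 percentage points)

- part of the substrate that has reacted at the end, gamma
- part of the substrate that has reacted at the end, delta
- what raising the equivalents of scavenger from its lowest to its highest value here does to the part of the substrate that has reacted (changes below 5 percentage points count as none) (no change / it falls / it rises)

The substrate readings of Friday's and Sunday's runs lie within 1.5 percentage points of each other at each time, although the scavenger differs, so take their means: 7.50% at 60.0 s and 5.50% at 90.0 s.

Now define the running half-life: the time the substrate needs to halve, reckoned from two successive readings as if that stretch were first order. From 30.0 s to 60.0 s it is 24.5 s. From 60.0 s to 90.0 s it is longer, 67.0 s, but that is a rough reading, resting on a drop of 2 points. The next stretch, from 90.0 s to 120 s, reads 8.67 s, but its end readings are 0% and 1% with a scatter of 1.5 points, so I leave it out. The readings show no steady half-life and no clear drift, so I take the first two values as a range.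

That gives a bracket for 3.0 min. Carrying the shorter value on from 60.0 s gives the bound from above, 99.7% reacted. Carrying the longer value on from 90.0 s gives the bound from below, 97.8%, provided the half-life stays within that range. The gap, 1.9 points, is smaller than the 5 points that counts as a change, so I expect no change, though 1.80 equiv of scavenger in delta lies beyond the tested amounts.

The forecast gives 99.5% for gamma, 99.5% for delta and "no change", holding that “The scavenger therefore seems not to compete for reagent or influence substrate loss”; its values lie inside my bracket.

The flask gives 99.2% for gamma and 99.3% for delta, inside the bracket, and no change, with a shift of 0.083 points.

    substrate + reagent → intermediate + released group (k = 0.939 /M/s)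
    intermediate → product (k = 0.0153 /s)
    substrate + released group ⇌ idle adduct, settled at all times (K = 7.10 /M)
    scavenger + released group → scavenged by-product (k = 0.714 /M/s)

In gamma the substrate falls from 4.32% at 1.50 min to 0.753% at 3.00 min, a running half-life of 35.7 s, which lies between the two read values. Now read delta earlier, at 80 s. Carrying the mean at 60.0 s forward with the shorter value gives 95.7% reacted, and with the longer value 93.9%. That flask shows 94.9% reacted, with 5.15% of the substrate left.

Readings and results stem from a simulated flask on assumed constants; noise was put on by code.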